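The route rests on cutting ring A at two neighbouring bonds, C6–O (the diaryl ether) and C1–CO2H. In ring A the carboxyl carbon C1 sits between the C2 methoxy group and the C6 aryloxy group, which is exactly the pattern left when a nucleophile and then an electrophile add across a 3-methoxybenzyne. The key step therefore joins the ring B phenoxide, the ring A aryne and CO2 in one operation. Its precursor is an enantiopure 3-methoxy-2-(trimethylsilyl)aryl triflate that already carries the (R)-1-methoxy-3-methylbutyl side chain; the partner is a ring B phenol whose aldehyde is a dioxolane and whose second hydroxyl is an allyl ether.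

Key step: step 14

Remark (numbering): ring A is the benzoic acid ring, with C1 bearing the carboxyl group, C2 the methoxy group, C3 the side chain and C6 the aryloxy group; ring B is the formyl-bearing phenol ring.
Remark (protecting groups): the benzylic methyl ether on the oxygen-rich ring A is assumed to ionise in strong acid, so ring B carries an allyl ether and a 1,3-dioxolane, removable with zerovalent palladium and dilute acid; an acetal-type phenol ether would need acid strong enough to endanger the stereocentre.
Remark (salts): alkoxide, phenoxide and carboxylate salts that are only the deprotonated or work-up forms of a numbered compound are not numbered separately.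

Step 1
Reactants: 1 resorcinol; 2 isovaleryl chloride (3-methylbutanoyl chloride)
Product: 3 1-(2,4-dihydroxyphenyl)-3-methylbutan-1-one
Conditions: AlCl3, PhNO2, 0 → 60 °C; aq. HCl
Reagents that add atoms: none
Why: Friedel–Crafts acylation (by way of O-acylation and Fries shift) goes to C4 of resorcinol, ortho to one hydroxyl and para to the other, and stops after one acylation because the chelated ketone deactivates the ring.

Step 2
Reactants: 3 1-(2,4-dihydroxyphenyl)-3-methylbutan-1-one
Product: 4 1-[2-hydroxy-4-(prop-2-en-1-yloxy)phenyl]-3-methylbutan-1-one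
Conditions: allyl bromide (1.05 equiv), K2CO3, acetone, reflux
Reagents that add atoms: allyl bromide, C=CCBr
Why: Williamson etherification should be selective for the 4-hydroxyl, because the 2-hydroxyl is held in a hydrogen bond to the ketone and is much less nucleophilic under mild carbonate conditions.

Step 3
Reactants: 4 1-[2-hydroxy-4-(prop-2-en-1-yloxy)phenyl]-3-methylbutan-1-one
Product: 5 1-[2-methoxy-4-(prop-2-en-1-yloxy)phenyl]-3-methylbutan-1-one
Conditions: MeI, K2CO3, DMF, 50 °C
Reagents that add atoms: iodomethane, CI
Why: More forcing Williamson methylation in a dipolar aprotic solvent alkylates the remaining chelated phenol, the usual second alkylation of a 2-hydroxyaryl ketone.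

Step 4
Reactants: 5 1-[2-methoxy-4-(prop-2-en-1-yloxy)phenyl]-3-methylbutan-1-one
Product: 6 (1R)-1-[2-methoxy-4-(prop-2-en-1-yloxy)phenyl]-3-methylbutan-1-ol
Conditions: RuCl[(R,R)-TsDPEN](p-cymene) (1–2 mol %), HCO2Na, H2O/MeOH, 40 °C
Reagents that add atoms: none
Why: Noyori–Ikariya asymmetric transfer hydrogenation sets the stereocentre: the CH–π contact between the ketone aryl ring and the p-cymene ligand fixes the face of hydride delivery, so the (R,R)-TsDPEN complex, which turns acetophenone into (R)-1-phenylethanol, should give the (R)-carbinol here (aryl and alkyl hold the same CIP ranks), and the near-neutral formate medium spares the acid-sensitive carbinol and the allyl ether.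

Step 5
Reactants: 6 (1R)-1-[2-methoxy-4-(prop-2-en-1-yloxy)phenyl]-3-methylbutan-1-ol
Product: 7 2-methoxy-1-[(1R)-1-methoxy-3-methylbutyl]-4-(prop-2-en-1-yloxy)benzene
Conditions: NaH, MeI, THF, 0 °C → rt
Reagents that add atoms: iodomethane, CI
Why: Williamson methylation of the sodium alkoxide forms the O–CH3 bond without touching the C–O bond at the stereocentre, so the (R) configuration is retained.

Step 6
Reactants: 7 2-methoxy-1-[(1R)-1-methoxy-3-methylbutyl]-4-(prop-2-en-1-yloxy)benzene
Product: 8 3-methoxy-4-[(1R)-1-methoxy-3-methylbutyl]phenol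
Conditions: Pd(PPh3)4 (3 mol %), morpholine, THF, rt; neutral work-up
Reagents that add atoms: none
Why: Tsuji–Trost deallylation, in which zerovalent palladium ionises the aryl allyl ether to a π-allyl complex that morpholine captures, frees the phenol under non-acidic conditions that leave both methyl ethers and the stereocentre alone.

Step 7
Reactants: 8 3-methoxy-4-[(1R)-1-methoxy-3-methylbutyl]phenol
Product: 9 3-methoxy-4-[(1R)-1-methoxy-3-methylbutyl]phenyl N-(propan-2-yl)carbamate
Conditions: i-PrNCO, Et3N (cat.), CH2Cl2, rt
Reagents that add atoms: isopropyl isocyanate, CC(C)N=C=O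
Why: Base-catalysed addition of the phenol to the isocyanate gives the N-isopropyl carbamate, the removable directing group needed for the ortho-silylation.

Step 8
Reactants: 9 3-methoxy-4-[(1R)-1-methoxy-3-methylbutyl]phenyl N-(propan-2-yl)carbamate
Product: 13 3-methoxy-4-[(1R)-1-methoxy-3-methylbutyl]-2-(trimethylsilyl)phenyl N-(propan-2-yl)carbamate, via N-silyl carbamate 10 (not isolated), via aryllithium 11 (not isolated), via N-silyl C-silyl carbamate 12 (not isolated)
Conditions: TBSOTf (1.05 equiv), TMEDA, Et2O, 0 °C → rt; n-BuLi, TMEDA, −78 °C; TMSCl, −78 °C → rt; brief aq. NaHSO4 wash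
Reagents that add atoms: chlorotrimethylsilane, C[Si](C)(C)Cl; tert-butyldimethylsilyl triflate (silicon present only in 10–12), CC(C)(C)[Si](C)(C)OS(=O)(=O)C(F)(F)F
Why: Directed ortho-metalation: after in situ N-silylation the carbamate and the methoxy group together direct lithiation to the carbon between them, TMSCl silylates the aryllithium, and the low temperature should keep the tertiary benzylic C–H of the side chain untouched.

Step 9
Reactants: 13 3-methoxy-4-[(1R)-1-methoxy-3-methylbutyl]-2-(trimethylsilyl)phenyl N-(propan-2-yl)carbamate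
Product: 15 3-methoxy-4-[(1R)-1-methoxy-3-methylbutyl]-2-(trimethylsilyl)phenyl trifluoromethanesulfonate, via silyl phenol 14 (not isolated)
Conditions: DBU, Et2NH, MeCN, 40 °C; then PhNTf2, rt
Reagents that add atoms: N-phenylbis(trifluoromethanesulfonimide), O=S(=O)(N(c1ccccc1)S(=O)(=O)C(F)(F)F)C(F)(F)F
Why: DBU triggers E1cB loss of isopropyl isocyanate (trapped by Et2NH as a urea) to release the phenoxide, which PhNTf2 triflates in the same flask, the established way from a silyl carbamate to an ortho-silylaryl triflate.

Step 10
Reactants: 16 2-methoxy-4-methylphenol (creosol)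
Product: 18 2-hydroxy-3-methoxy-5-methylbenzaldehyde, via salicyl alcohol 17 (not isolated)
Conditions: (CH2O)n, MgCl2, Et3N, MeCN, reflux; aq. HCl
Reagents that add atoms: formaldehyde (as paraformaldehyde), C=O
Why: Casnati–Skattebøl ortho-formylation: the magnesium phenoxide directs formaldehyde to the only free ortho position, and a second equivalent of formaldehyde oxidises the resulting benzylic alkoxide by hydride transfer.

Step 11
Reactants: 18 2-hydroxy-3-methoxy-5-methylbenzaldehyde
Product: 19 2,3-dihydroxy-5-methylbenzaldehyde
Conditions: BBr3, CH2Cl2, −78 °C → rt; H2O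
Reagents that add atoms: none
Why: Lewis-acid ether cleavage with BBr3 (bromide attacks the O-methyl carbon of the boron-bound ether) removes the aryl methyl ether while the aldehyde survives, as in the demethylation of ortho-vanillin.

Step 12
Reactants: 19 2,3-dihydroxy-5-methylbenzaldehyde
Product: 20 2-hydroxy-5-methyl-3-(prop-2-en-1-yloxy)benzaldehyde
Conditions: NaH (2.2 equiv), DMSO, rt; allyl bromide (1.0 equiv), rt; aq. HCl
Reagents that add atoms: allyl bromide, C=CCBr
Why: Regioselective mono-O-alkylation of the catechol dianion: the 2-phenoxide is delocalised into the formyl group and chelated, so one equivalent of allyl bromide should alkylate the more nucleophilic 3-phenoxide.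

Step 13
Reactants: 20 2-hydroxy-5-methyl-3-(prop-2-en-1-yloxy)benzaldehyde
Product: 21 2-(1,3-dioxolan-2-yl)-4-methyl-6-(prop-2-en-1-yloxy)phenol
Conditions: HOCH2CH2OH, p-TsOH·H2O (cat.), toluene, reflux, Dean–Stark
Reagents that add atoms: ethylene glycol, OCCO
Why: Acid-catalysed acetalisation with azeotropic removal of water gives the cyclic acetal, which is inert to base, fluoride and carbanions, at a temperature far below that of a Claisen rearrangement of the allyl ether.

Step 14
Reactants: 15 3-methoxy-4-[(1R)-1-methoxy-3-methylbutyl]-2-(trimethylsilyl)phenyl trifluoromethanesulfonate; 21 2-(1,3-dioxolan-2-yl)-4-methyl-6-(prop-2-en-1-yloxy)phenol; 22 carbon dioxide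
Product: 25 6-[2-(1,3-dioxolan-2-yl)-4-methyl-6-(prop-2-en-1-yloxy)phenoxy]-2-methoxy-3-[(1R)-1-methoxy-3-methylbutyl]benzoic acid, via aryne 23 (not isolated), via aryl anion 24 (not isolated)
Conditions: 21 (1.5 equiv), KH, THF, 0 °C; then 18-crown-6, KF, CO2 (1 atm), slow addition of 15, 0 °C → rt; cold aq. HCl to pH 3
Reagents that add atoms: none
Why: Proposed new method: fluoride attacks silicon of 15 and triflate leaves to give aryne 23, the crown-ether-separated phenoxide of 21 adds to aryne carbon C6, and the aryl anion 24 thus formed at C1 is intercepted by dissolved CO2, so that the C6–O and C1–CO2 bonds arise in one operation. The closest known reaction types are the fluoride-mediated three-component coupling of arynes, amines and CO2 to anthranilic acids and the O-arylation of phenols by arynes, which are merged here. The addition must be regioselective, and the C2 methoxy group secures this: its inductive pull and the distortion it imposes on the aryne send the nucleophile to the remote carbon C6 and leave the charge at C1 beside the C–O bond, a preference reinforced by the lower steric demand at C6. Carboxylation must outrun protonation, which the absence of any O–H or N–H donor (phenoxide pre-formed with KH, THF in place of MeCN) and the CO2 atmosphere should ensure, while slow addition of 15 keeps the hindered product carboxylate from competing for the aryne. The ring B aldehyde is masked as the dioxolane because a free formyl group would capture 24 intramolecularly, and the allyl ether is inert to fluoride and to the aryl anion. No ring is closed and no stereocentre is formed, the (R) centre being a spectator under these conditions free of acid and of strong soluble base.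

Step 15
Reactants: 25 6-[2-(1,3-dioxolan-2-yl)-4-methyl-6-(prop-2-en-1-yloxy)phenoxy]-2-methoxy-3-[(1R)-1-methoxy-3-methylbutyl]benzoic acid
Product: 27 6-(2-formyl-6-hydroxy-4-methylphenoxy)-2-methoxy-3-[(1R)-1-methoxy-3-methylbutyl]benzoic acid, via phenol acetal acid 26 (not isolated)
Conditions: Pd(PPh3)4 (5 mol %), morpholine, THF, rt; then 0.5 M aq. HCl, THF, rt
Reagents that add atoms: water, O
Why: Tsuji–Trost deallylation with morpholine as allyl acceptor frees the ring B hydroxyl, and dilute aqueous acid then hydrolyses the aryl dioxolane through its oxocarbenium ion far faster than it could ionise the benzylic methyl ether, so the (R) centre should be preserved.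

Compound list
1 | resorcinol | Oc1cccc(O)c1 | starting material
2 | isovaleryl chloride (3-methylbutanoyl chloride) | CC(C)CC(=O)Cl | starting material
3 | 1-(2,4-dihydroxyphenyl)-3-methylbutan-1-one | CC(C)CC(=O)c1ccc(O)cc1O | intermediate
4 | 1-[2-hydroxy-4-(prop-2-en-1-yloxy)phenyl]-3-methylbutan-1-one | CC(C)CC(=O)c1ccc(OCC=C)cc1O | intermediate
5 | 1-[2-methoxy-4-(prop-2-en-1-yloxy)phenyl]-3-methylbutan-1-one | CC(C)CC(=O)c1ccc(OCC=C)cc1OC | intermediate
6 | (1R)-1-[2-methoxy-4-(prop-2-en-1-yloxy)phenyl]-3-methylbutan-1-ol | COc1cc(OCC=C)ccc1[C@@H](CC(C)C)O | intermediate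
7 | 2-methoxy-1-[(1R)-1-methoxy-3-methylbutyl]-4-(prop-2-en-1-yloxy)benzene | COc1cc(OCC=C)ccc1[C@@H](CC(C)C)OC | intermediate
8 | 3-methoxy-4-[(1R)-1-methoxy-3-methylbutyl]phenol | COc1cc(O)ccc1[C@@H](CC(C)C)OC | intermediate
9 | 3-methoxy-4-[(1R)-1-methoxy-3-methylbutyl]phenyl N-(propan-2-yl)carbamate | COc1cc(OC(=O)NC(C)C)ccc1[C@@H](CC(C)C)OC | intermediate
10 | 3-methoxy-4-[(1R)-1-methoxy-3-methylbutyl]phenyl N-(tert-butyldimethylsilyl)-N-(propan-2-yl)carbamate | COc1cc(OC(=O)N(C(C)C)[Si](C)(C)C(C)(C)C)ccc1[C@@H](CC(C)C)OC | intermediate
11 | 2-lithio-3-methoxy-4-[(1R)-1-methoxy-3-methylbutyl]phenyl N-(tert-butyldimethylsilyl)-N-(propan-2-yl)carbamate | COc1c([Li])c(OC(=O)N(C(C)C)[Si](C)(C)C(C)(C)C)ccc1[C@@H](CC(C)C)OC | intermediate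
12 | 3-methoxy-4-[(1R)-1-methoxy-3-methylbutyl]-2-(trimethylsilyl)phenyl N-(tert-butyldimethylsilyl)-N-(propan-2-yl)carbamate | COc1c([Si](C)(C)C)c(OC(=O)N(C(C)C)[Si](C)(C)C(C)(C)C)ccc1[C@@H](CC(C)C)OC | intermediate
13 | 3-methoxy-4-[(1R)-1-methoxy-3-methylbutyl]-2-(trimethylsilyl)phenyl N-(propan-2-yl)carbamate | COc1c([Si](C)(C)C)c(OC(=O)NC(C)C)ccc1[C@@H](CC(C)C)OC | intermediate
14 | 3-methoxy-4-[(1R)-1-methoxy-3-methylbutyl]-2-(trimethylsilyl)phenol | COc1c([Si](C)(C)C)c(O)ccc1[C@@H](CC(C)C)OC | intermediate
15 | 3-methoxy-4-[(1R)-1-methoxy-3-methylbutyl]-2-(trimethylsilyl)phenyl trifluoromethanesulfonate | COc1c([Si](C)(C)C)c(OS(=O)(=O)C(F)(F)F)ccc1[C@@H](CC(C)C)OC | intermediate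
16 | 2-methoxy-4-methylphenol (creosol) | COc1cc(C)ccc1O | starting material
17 | 2-(hydroxymethyl)-6-methoxy-4-methylphenol | COc1cc(C)cc(CO)c1O | intermediate
18 | 2-hydroxy-3-methoxy-5-methylbenzaldehyde | COc1cc(C)cc(C=O)c1O | intermediate
19 | 2,3-dihydroxy-5-methylbenzaldehyde | Cc1cc(O)c(O)c(C=O)c1 | intermediate
20 | 2-hydroxy-5-methyl-3-(prop-2-en-1-yloxy)benzaldehyde | C=CCOc1cc(C)cc(C=O)c1O | intermediate
21 | 2-(1,3-dioxolan-2-yl)-4-methyl-6-(prop-2-en-1-yloxy)phenol | C=CCOc1cc(C)cc(C2OCCO2)c1O | intermediate
22 | carbon dioxide | O=C=O | starting material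
23 | 1,2-didehydro-3-methoxy-4-[(1R)-1-methoxy-3-methylbutyl]benzene (aryne) | COC1=C([C@@H](CC(C)C)OC)C=CC#C1 | intermediate
24 | potassium 2-[2-(1,3-dioxolan-2-yl)-4-methyl-6-(prop-2-en-1-yloxy)phenoxy]-6-methoxy-5-[(1R)-1-methoxy-3-methylbutyl]benzen-1-ide | COc1c([C@@H](CC(C)C)OC)ccc(Oc2c(OCC=C)cc(C)cc2C3OCCO3)[c-]1.[K+] | intermediate
25 | 6-[2-(1,3-dioxolan-2-yl)-4-methyl-6-(prop-2-en-1-yloxy)phenoxy]-2-methoxy-3-[(1R)-1-methoxy-3-methylbutyl]benzoic acid | COc1c([C@@H](CC(C)C)OC)ccc(Oc2c(OCC=C)cc(C)cc2C3OCCO3)c1C(=O)O | intermediate
26 | 6-[2-(1,3-dioxolan-2-yl)-6-hydroxy-4-methylphenoxy]-2-methoxy-3-[(1R)-1-methoxy-3-methylbutyl]benzoic acid | COc1c([C@@H](CC(C)C)OC)ccc(Oc2c(O)cc(C)cc2C3OCCO3)c1C(=O)O | intermediate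
27 | 6-(2-formyl-6-hydroxy-4-methylphenoxy)-2-methoxy-3-[(1R)-1-methoxy-3-methylbutyl]benzoic acid | COc1c([C@@H](CC(C)C)OC)ccc(Oc2c(O)cc(C)cc2C=O)c1C(=O)O | target

Total step count: 15 (nine to the ring A aryne precursor, four to the ring B phenol, the coupling, and one deprotection operation).
Longest linear sequence: 11 steps (steps 1–9, 14 and 15).

Steps most likely to fail

Step 14 (proposed new method). What may go wrong: protonation of the aryl anion by adventitious water, solvent or crown ether outrunning carboxylation; reversible carbonate formation tying up the phenoxide so that the aryne is consumed by fluoride or by the product carboxylate; or loss of regiocontrol in the addition. The fallback uses known chemistry only and makes the ether bond and the carboxyl group in separate operations. It sets out from 15 and 21: CsF in MeCN at room temperature should give, by the established O-arylation of a free phenol with an aryne (the phenol O–H quenches the aryl anion), the C1-unsubstituted diaryl ether F1, with the same regiochemistry as in the main route. Deallylation with Pd(PPh3)4 and morpholine then gives the free phenol diaryl ether F2; this comes first because an aryl allyl ether would be deprotonated by the next reagent. F2 is treated with n-BuLi/TMEDA (2.2 equiv, one consumed by the phenol) in THF at −78 → −20 °C, which should lithiate C1 of ring A, the only position flanked by two ether oxygens (directed ortho-metalation), the low temperature sparing the dioxolane. Quenching with CO2 and acidifying to pH 3 brings the fallback back to the route at 26, which needs only the aqueous acid stage of step 15.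

Step 8. What may go wrong: deprotonation at the tertiary benzylic C–H beside the side-chain methoxy group, eroding the stereocentre; ionisation of the benzylic ether by the silyl triflate; or lithiation at the wrong carbon of the crowded ring. The fallback runs the metalation on the lithium alkoxide of the carbinol, whose benzylic C–H cannot be removed, and uses an N,N-diethylcarbamate that needs no silyl triflate. It sets out from 3: ClC(O)NEt2 and K2CO3 in MeCN should carbamoylate the unchelated 4-hydroxyl to give the hydroxy keto carbamate F3, and MeI/K2CO3 in DMF then gives the methoxy keto carbamate F4. The transfer hydrogenation of step 4 gives the (R)-carbinol carbamate F5. s-BuLi (2.2 equiv)/TMEDA in THF at −78 °C followed by TMSCl gives the O,C-bis-silyl carbamate F6, whose silyl ether is cleaved by K2CO3 in MeOH to the C-silyl carbinol carbamate F7. NaH/MeI gives the C-silyl methyl ether carbamate F8, and LiAlH4 in THF cleaves the carbamate to the silyl phenol 14, where the fallback comes back to the route; triflation with PhNTf2 as in the second stage of step 9 then gives 15.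

Step 4. What may go wrong: slow or incomplete hydride transfer to the electron-rich, ortho-substituted ketone, and poor facial selectivity because the isobutyl group is not much smaller than the twisted aryl group. The fallback replaces metal–ligand bifunctional transfer hydrogenation by a Corey–Bakshi–Shibata reduction, in which a chiral Lewis acid binds the ketone and delivers a boron hydride. It sets out from 5: (S)-2-methyl-CBS-oxazaborolidine (catalytic) with catecholborane in toluene at −78 °C, a reductant that does not hydroborate the allyl ether at this temperature, should place the aryl group in the large-group position and give the (R)-carbinol, coming back to the route at 6; no new compound is involved.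

Further compounds
F1 | step 14 | 2-{2-{3-methoxy-4-[(1R)-1-methoxy-3-methylbutyl]phenoxy}-5-methyl-3-(prop-2-en-1-yloxy)phenyl}-1,3-dioxolane | COc1cc(Oc2c(OCC=C)cc(C)cc2C3OCCO3)ccc1[C@@H](CC(C)C)OC
F2 | step 14 | 3-(1,3-dioxolan-2-yl)-2-{3-methoxy-4-[(1R)-1-methoxy-3-methylbutyl]phenoxy}-5-methylphenol | COc1cc(Oc2c(O)cc(C)cc2C3OCCO3)ccc1[C@@H](CC(C)C)OC
F3 | step 8 | 3-hydroxy-4-(3-methylbutanoyl)phenyl N,N-diethylcarbamate | CCN(CC)C(=O)Oc1ccc(C(=O)CC(C)C)c(O)c1
F4 | step 8 | 3-methoxy-4-(3-methylbutanoyl)phenyl N,N-diethylcarbamate | CCN(CC)C(=O)Oc1ccc(C(=O)CC(C)C)c(OC)c1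
F5 | step 8 | 4-[(1R)-1-hydroxy-3-methylbutyl]-3-methoxyphenyl N,N-diethylcarbamate | COc1cc(OC(=O)N(CC)CC)ccc1[C@@H](CC(C)C)O
F6 | step 8 | 3-methoxy-4-[(1R)-3-methyl-1-(trimethylsilyloxy)butyl]-2-(trimethylsilyl)phenyl N,N-diethylcarbamate | COc1c([Si](C)(C)C)c(OC(=O)N(CC)CC)ccc1[C@@H](CC(C)C)O[Si](C)(C)C
F7 | step 8 | 4-[(1R)-1-hydroxy-3-methylbutyl]-3-methoxy-2-(trimethylsilyl)phenyl N,N-diethylcarbamate | COc1c([Si](C)(C)C)c(OC(=O)N(CC)CC)ccc1[C@@H](CC(C)C)O
F8 | step 8 | 3-methoxy-4-[(1R)-1-methoxy-3-methylbutyl]-2-(trimethylsilyl)phenyl N,N-diethylcarbamate | COc1c([Si](C)(C)C)c(OC(=O)N(CC)CC)ccc1[C@@H](CC(C)C)OC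
F0 | step 4 | none | none
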